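## Retrosynthetic overview

- Last C–C bond: the diaryl ketone is not made by ArM + ArCHO/oxidation or by Friedel–Crafts acylation. It comes from an acetal-tethered anionic O→C aroyl transfer inside a 3-aryloxyphthalide. The lactone C=O becomes the ketone, the acetal CH becomes CHO, and the tether O becomes the ring-A OH.
- The 3-aryloxyphthalide is cut at its C–O bond into a ring-B pseudo-acid (3-hydroxyphthalide) and a fully substituted ring-A iodophenol.
- Ring B is built de novo by a formyl-directed Diels–Alder/aromatisation. A prenyl-bearing Chan-type bis(silyloxy)diene reacts with allyl 4-oxobut-2-ynoate, which places all five substituents in one step.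
- Ring A comes from orcinol monomethyl ether by sequential Br, Cl and I substitution.
- Ring order: ring A is purchased, ring B forms in step 9, and a temporary γ-lactone forms in step 11 and is opened in step 13.

Assumption: the target has no stereocentre and no configurationally stable axis, so "single enantiomer" has no consequence. The one transient stereocentre (C3 of compounds 16 and 17) is racemic and is destroyed in step 13.

## Ring A fragment

**Step 1**
- Reactants: 1, 3-methoxy-5-methylphenol
- Product: 2, 2-bromo-5-methoxy-3-methylphenol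
- Conditions: NBS (1.0 equiv), i-Pr2NH (10 mol %), CH2Cl2, 0 °C to rt, dark
- Reagents that add atoms: N-bromosuccinimide, O=C1CCC(=O)N1Br
- Why: Amine-mediated ortho-selective SEAr bromination of a phenol; of the two ortho sites, the one para to OMe and next to CH3 is more activated than the C–H wedged between the two oxygens.

**Step 2**
- Reactants: 2, 2-bromo-5-methoxy-3-methylphenol
- Product: 3, 2-bromo-4-chloro-5-methoxy-3-methylphenol
- Conditions: SO2Cl2 (1.05 equiv), Et2O/CH2Cl2, 0 °C, dark
- Reagents that add atoms: sulfuryl chloride, O=S(=O)(Cl)Cl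
- Why: SEAr chlorination goes para to the free OH at the remaining position flanking the methyl group, because in orcinol-type rings the C–H between the two oxygens reacts last.

**Step 3**
- Reactants: 3, 2-bromo-4-chloro-5-methoxy-3-methylphenol
- Product: 4, 2-bromo-4-chloro-6-iodo-5-methoxy-3-methylphenol
- Conditions: NIS (1.1 equiv), TFA (10 mol %), MeCN, 0 °C to rt
- Reagents that add atoms: N-iodosuccinimide, O=C1CCC(=O)N1I
- Why: Electrophilic iodination is unambiguous because only one aromatic C–H remains, and it is ortho to both OH and OMe.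

## Diene

**Step 4**
- Reactants: 5, methyl acetoacetate; 6, prenyl bromide (1-bromo-3-methylbut-2-ene)
- Product: 7, methyl 7-methyl-3-oxooct-6-enoate
- Conditions: NaH, THF, 0 °C; n-BuLi, 0 °C; then 6, 0 °C to rt
- Reagents that add atoms: prenyl bromide (6), CC(C)=CCBr
- Why: Weiler dianion alkylation; the γ-carbanion is the most nucleophilic site and undergoes SN2 with the allylic bromide.

**Step 5**
- Reactants: 7, methyl 7-methyl-3-oxooct-6-enoate
- Product: 8, methyl 7-methyl-3-(trimethylsilyloxy)octa-2,6-dienoate (C2=C3 geometry irrelevant)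
- Conditions: Me3SiCl, Et3N, toluene, rt, 48 h
- Reagents that add atoms: chlorotrimethylsilane, C[Si](C)(C)Cl
- Why: Soft enolisation and O-silylation of the β-keto ester, which is the standard first stage of Chan-diene synthesis.

**Step 6**
- Reactants: 8, methyl 7-methyl-3-(trimethylsilyloxy)octa-2,6-dienoate
- Product: 9, 1-methoxy-7-methyl-1,3-bis(trimethylsilyloxy)octa-1,3,6-triene (mainly 3Z, with the chain on the outside of the s-cis diene)
- Conditions: LDA, THF, −78 °C; Me3SiCl, −78 °C to rt; filtered under Ar and used crude
- Reagents that add atoms: chlorotrimethylsilane, C[Si](C)(C)Cl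
- Why: Kinetic γ-deprotonation of the vinylogous ester followed by O-silylation gives the 1,3-bis(silyloxy)diene, whose geometry is lost later on aromatisation.

## Dienophile

**Step 7**
- Reactants: 10, 3,3-diethoxyprop-1-yne; 11, allyl chloroformate
- Product: 12, allyl 4,4-diethoxybut-2-ynoate
- Conditions: n-BuLi, THF, −78 °C; then 11, −78 to 0 °C
- Reagents that add atoms: allyl chloroformate (11), C=CCOC(=O)Cl
- Why: C-acylation of a lithium acetylide by a chloroformate; this carbonyl carbon ends up as the benzophenone C=O.

**Step 8**
- Reactants: 12, allyl 4,4-diethoxybut-2-ynoate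
- Product: 13, allyl 4-oxobut-2-ynoate (used immediately)
- Conditions: HCO2H (98 %), CHCl3, rt
- Reagents that add atoms: formic acid, O=CO (supplies the aldehyde oxygen)
- Why: Formolysis of an acetylenic acetal, which is strong enough to cleave the deactivated acetal and leaves the allyl ester and the alkyne intact.

## Assembly

**Step 9**
- Reactants: 9, the bis(silyloxy)diene (1.3 equiv); 13, allyl 4-oxobut-2-ynoate
- Product: 14, allyl 2-formyl-3,5-dihydroxy-6-(3-methylbut-2-en-1-yl)benzoate
- Conditions: PhMe, −78 °C to rt, 6 h; then Et3N·3HF (or 1 M HCl), THF, 0 °C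
- Reagents that add atoms: none
- Why: Normal-demand Diels–Alder benzannulation in which CHO is the stronger acceptor, so the nucleophilic prenyl-bearing diene terminus bonds to the alkyne carbon β to CHO (the ester-bearing carbon) and the ketene-acetal carbon bonds next to CHO; loss of MeOH and desilylation then aromatise the adduct.

**Step 10**
- Reactants: 14, allyl 2-formyl-3,5-dihydroxy-6-prenylbenzoate
- Product: 15, allyl 3,5-bis(tert-butyldimethylsilyloxy)-2-formyl-6-(3-methylbut-2-en-1-yl)benzoate
- Conditions: TBSOTf (2.5 equiv), 2,6-lutidine, CH2Cl2, −78 to 0 °C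
- Reagents that add atoms: TBSOTf, CC(C)(C)[Si](C)(C)OS(=O)(=O)C(F)(F)F
- Why: Phenol silylation; the triflate is reactive enough for the chelated OH, and the buffered medium spares the prenyl group.

**Step 11**
- Reactants: 15, the bis-TBS allyl ester
- Product: 16, (±)-4,6-bis(tert-butyldimethylsilyloxy)-3-hydroxy-7-(3-methylbut-2-en-1-yl)isobenzofuran-1(3H)-one (ring–chain tautomer of the 2-formylbenzoic acid)
- Conditions: Pd(PPh3)4 (5 mol %), PhSiH3 (2 equiv), CH2Cl2, rt
- Reagents that add atoms: none
- Why: Tsuji–Trost deallylation with a silane scavenger, chosen because amine scavengers would give 3-aminophthalides; the freed acid closes onto the neighbouring CHO.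

**Step 12**
- Reactants: 16, the 3-hydroxyphthalide; 4, 2-bromo-4-chloro-6-iodo-5-methoxy-3-methylphenol
- Product: 17, (±)-3-(2-bromo-4-chloro-6-iodo-5-methoxy-3-methylphenoxy)-4,6-bis(tert-butyldimethylsilyloxy)-7-(3-methylbut-2-en-1-yl)isobenzofuran-1(3H)-one
- Conditions: 1-chloro-N,N,2-trimethylpropenylamine, CH2Cl2, 0 °C (gives the 3-chlorophthalide); then 4, i-Pr2NEt, −20 °C to rt
- Reagents that add atoms: none beyond reactant 4
- Why: Pseudo-acid chloride formation followed by SN1-like O-alkylation of the acidic phenol at C3 (standard 3-halophthalide chemistry, with the cation stabilised by the o,p-silyloxy groups); C-alkylation is impossible because ring A has no C–H.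

**Step 13**
- Reactants: 17, the 3-aryloxyphthalide
- Product: 18, 2-(3-bromo-5-chloro-2-hydroxy-6-methoxy-4-methylbenzoyl)-4,6-bis(tert-butyldimethylsilyloxy)-3-(3-methylbut-2-en-1-yl)benzaldehyde
- Conditions: i-PrMgCl·LiCl (1.1 equiv), THF (0.02 M), −78 to −30 °C; AcOH/THF quench at −78 °C; work-up in the dark
- Reagents that add atoms: none
- Why: Proposed new method: chemoselective I/Mg exchange (C–I far faster than C–Br or C–Cl) places an aryl-Mg carbon 1,5 to the lactone carbonyl, which it attacks from the lactone face through a six-membered transition state to give an unstrained bicyclo[3.2.1] alkoxide; collapse breaks C1–O2 to form the ketone, and the resulting hemiacetal alkoxide expels the ring-A phenoxide to form the CHO, so the hindered ketone, the aldehyde and the phenol are unmasked together with no redox step; the closest known reactions are Parham cycliacylation and the halogen–metal-exchange-triggered anionic Fries rearrangement.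

**Step 14**
- Reactants: 18, bis-TBS pestalone G
- Product: 19, pestalone G, 2-(3-bromo-5-chloro-2-hydroxy-6-methoxy-4-methylbenzoyl)-4,6-dihydroxy-3-(3-methylbut-2-en-1-yl)benzaldehyde
- Conditions: Et3N·3HF, THF, 0 °C to rt, dark
- Reagents that add atoms: none
- Why: Fluoride desilylation of the aryl silyl ethers in a slightly acidic, non-nucleophilic medium avoids the base-, nucleophile- and light-induced isomerisation of 2-formylaryl ketones to phthalides, and also avoids prenyl/phenol cyclisation.

## Compound list

| No. | Name | SMILES | Role |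
|---|---|---|---|
| 1 | 3-methoxy-5-methylphenol | COc1cc(C)cc(O)c1 | starting material |
| 2 | 2-bromo-5-methoxy-3-methylphenol | COc1cc(O)c(Br)c(C)c1 | intermediate |
| 3 | 2-bromo-4-chloro-5-methoxy-3-methylphenol | COc1cc(O)c(Br)c(C)c1Cl | intermediate |
| 4 | 2-bromo-4-chloro-6-iodo-5-methoxy-3-methylphenol | COc1c(I)c(O)c(Br)c(C)c1Cl | intermediate |
| 5 | methyl acetoacetate | CC(=O)CC(=O)OC | starting material |
| 6 | prenyl bromide | CC(C)=CCBr | starting material |
| 7 | methyl 7-methyl-3-oxooct-6-enoate | COC(=O)CC(=O)CCC=C(C)C | intermediate |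
| 8 | methyl 7-methyl-3-(trimethylsilyloxy)octa-2,6-dienoate | COC(=O)C=C(CCC=C(C)C)O[Si](C)(C)C | intermediate |
| 9 | 1-methoxy-7-methyl-1,3-bis(trimethylsilyloxy)octa-1,3,6-triene | COC(=CC(=CCC=C(C)C)O[Si](C)(C)C)O[Si](C)(C)C | intermediate |
| 10 | 3,3-diethoxyprop-1-yne | C#CC(OCC)OCC | starting material |
| 11 | allyl chloroformate | C=CCOC(=O)Cl | starting material |
| 12 | allyl 4,4-diethoxybut-2-ynoate | C=CCOC(=O)C#CC(OCC)OCC | intermediate |
| 13 | allyl 4-oxobut-2-ynoate | C=CCOC(=O)C#CC=O | intermediate |
| 14 | allyl 2-formyl-3,5-dihydroxy-6-prenylbenzoate | C=CCOC(=O)c1c(C=O)c(O)cc(O)c1CC=C(C)C | intermediate |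
| 15 | allyl 3,5-bis(TBSO)-2-formyl-6-prenylbenzoate | C=CCOC(=O)c1c(C=O)c(O[Si](C)(C)C(C)(C)C)cc(O[Si](C)(C)C(C)(C)C)c1CC=C(C)C | intermediate |
| 16 | (±)-4,6-bis(TBSO)-3-hydroxy-7-prenylisobenzofuran-1(3H)-one | O=C1OC(O)c2c1c(CC=C(C)C)c(O[Si](C)(C)C(C)(C)C)cc2O[Si](C)(C)C(C)(C)C | intermediate |
| 17 | (±)-3-(2-bromo-4-chloro-6-iodo-5-methoxy-3-methylphenoxy)-4,6-bis(TBSO)-7-prenylisobenzofuran-1(3H)-one | O=C1OC(Oc3c(I)c(OC)c(Cl)c(C)c3Br)c2c1c(CC=C(C)C)c(O[Si](C)(C)C(C)(C)C)cc2O[Si](C)(C)C(C)(C)C | intermediate |
| 18 | bis-TBS pestalone G | COc1c(Cl)c(C)c(Br)c(O)c1C(=O)c1c(C=O)c(O[Si](C)(C)C(C)(C)C)cc(O[Si](C)(C)C(C)(C)C)c1CC=C(C)C | intermediate |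
| 19 | pestalone G (achiral) | COc1c(Cl)c(C)c(Br)c(O)c1C(=O)c1c(C=O)c(O)cc(O)c1CC=C(C)C | target |

## Step count

- Total steps: 14.
- Longest linear sequence: 9 (steps 4, 5, 6, 9, 10, 11, 12, 13, 14).

## Steps most likely to fail

1. **Step 13 (tethered O→C aroyl transfer).**
   - Risks: slow attack on the hindered lactone, internal proton transfer from C3–H, or loss of the aryloxide.
   - Fallback: drop the tether. Reduce 16 with NaBH4 to the 7-prenyl-4,6-bis(silyloxy)phthalide and add the arylmagnesium from O-silylated 4 intermolecularly. Then oxidise the resulting 2-(hydroxymethyl)benzophenone (as its lactol) to the keto-aldehyde with MnO2.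

2. **Step 9 (Diels–Alder of the ynal ester).**
   - Risks: Mukaiyama aldol or hetero-Diels–Alder reaction at CHO, and polymerisation of 13.
   - Fallback: give up de novo ring construction and decorate an existing arene. Take methyl 3,5-dihydroxybenzoate to its bis-silyl ether, formylate at C2 (Vilsmeier), brominate at C6, and install prenyl by Stille or Negishi coupling. This converges on the methyl-ester analogue of 15.

3. **Step 1 (which methyl-flanking site takes Br and which takes Cl).**
   - Risk: a mixture of the ortho-OH and para-OH bromides.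
   - Fallback: let a carbonyl group both block and direct. Start from 2-hydroxy-6-methoxy-4-methylbenzoic acid and chlorinate para to the chelated OH. Then brominate the only remaining site, ortho to OH. Finally convert CO2H into I by decarboxylative iodination (I2, K3PO4) to reach 4.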